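**Remarks on the chemistry**
- The SMILES is read literally: H-5 and the C10 methyl lie on the same face (cis-fused decalin; 3S,5S,8R,9R,10S). 3-OH, the C10 methyl, the C9 side chain and the C8 methyl share that face; 8-OH is on the other. The route is built for this diastereomer.
- The (2S,5S)-amine 7 is assumed to shield the diene face that leads to the enantiomer drawn for 12; if the opposite sense is found, the (2R,5R)-amine is used.

**Retrosynthetic overview**
1. Numbering: decalin C1–C10 (C3 secondary carbinol, C4 gem-dimethyl, C5/C10 ring fusion, C8 tertiary carbinol, C9 side-chain carbon), side chain C11–C22.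
2. Enabling feature: ring A is cis-fused to ring B, and its only functional carbon C3 sits between the C2 methylene and the quaternary C4. Ring A is therefore the α,α′-dianion of 3-methylbutan-2-one (C2–C3–C4) stitched across the C1 aldehyde and the C5=C6–C7=O enone of a ring B cyclohexenone: C1–C2 by aldol addition, C4–C5 by a Michael closure that can only give the cis junction.
3. Ring B first (step 5): Diels–Alder reaction of an (E)-2-methyl-2-enal (C1, C9–C12) with a chiral 1-amino-3-siloxy diene (C5–C8) sets C9 and C10; Rubottom oxidation sets C8. Ring A second (step 7).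
4. Afterwards the auxiliary oxygens at C1 and C7 are removed, the C12–C13 bond is made by Negishi coupling with an (E)-vinyl iodide (C13–C22), and C3 is set by Corey–Bakshi–Shibata reduction.

Key step: step 7

**Route**

Step 1
Reactants: 1 3-(benzyloxy)propanal; 2 2-(triphenylphosphoranylidene)propanal
Product: 3 (E)-5-(benzyloxy)-2-methylpent-2-enal
Conditions: toluene, 90 °C
Reagents that add atoms: none
Why: Wittig olefination with the stabilised formyl ylide should give the (E)-trisubstituted enal that carries C1 (CHO), C10 with its methyl, C9, C11 and C12.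

Step 2
Reactants: 4 butan-2-one; 5 N,N-dimethylformamide dimethyl acetal
Product: 6 (E)-1-(dimethylamino)pent-1-en-3-one
Conditions: neat, 100 °C, MeOH distilled off
Reagents that add atoms: none
Why: Enaminone formation by condensation of the amide acetal at the less hindered methyl group of the ketone; the minor methylene-derived isomer is removed by distillation.

Step 3
Reactants: 6 (E)-1-(dimethylamino)pent-1-en-3-one; 7 (2S,5S)-2,5-diphenylpyrrolidine
Product: 8 (E)-1-[(2S,5S)-2,5-diphenylpyrrolidin-1-yl]pent-1-en-3-one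
Conditions: AcOH (10 mol%), toluene, 90 °C, N2 stream
Reagents that add atoms: none
Why: Amine exchange on the vinylogous amide (addition–elimination), driven by loss of volatile dimethylamine, installs the C2-symmetric auxiliary.

Step 4
Reactants: 8 (E)-1-[(2S,5S)-2,5-diphenylpyrrolidin-1-yl]pent-1-en-3-one
Product: 10 (2S,5S)-1-[(1E,3Z)-3-(tert-butyldimethylsilyloxy)penta-1,3-dien-1-yl]-2,5-diphenylpyrrolidine, via potassium dienolate 9 (not isolated)
Conditions: KN(SiMe3)2, THF, −78 °C; TBSCl, −78 → 0 °C
Reagents that add atoms: tert-butyl(chloro)dimethylsilane CC(C)(C)[Si](C)(C)Cl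
Why: Kinetic deprotonation of the ethyl CH2 and O-silylation of the (Z)-enolate should give the electron-rich 1-amino-3-siloxy diene that carries C5–C8 and the future C8 methyl.

Step 5
Reactants: 3 (E)-5-(benzyloxy)-2-methylpent-2-enal; 10 chiral amino siloxy diene
Product: 12 (1S,6S)-6-[2-(benzyloxy)ethyl]-1,5-dimethyl-4-oxocyclohex-2-ene-1-carbaldehyde (C5 epimers), via cycloadduct 11 (not isolated)
Conditions: toluene, 4 Å MS, 25 → 45 °C; then HF (aq), MeCN, 0 °C
Reagents that add atoms: none
Why: Diels–Alder reaction with the amino terminus bonding to C10 and the methyl-bearing terminus to C9; suprafacial addition to the (E)-enal puts the C10 methyl and the C9 chain cis, the auxiliary fixes the diene face and so the absolute configuration, and HF unmasks the C7 ketone and eliminates the amine to the C5=C6 enone.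

Step 6
Reactants: 12 ring B enone aldehyde
Product: 14 (1S,5S,6R)-6-[2-(benzyloxy)ethyl]-1,5-dimethyl-4-oxo-5-(triethylsilyloxy)cyclohex-2-ene-1-carbaldehyde, via silyl dienol ether 13 (not isolated)
Conditions: Et3SiOTf, Et3N, CH2Cl2, −78 → 0 °C; then dimethyldioxirane, acetone, −78 °C
Reagents that add atoms: triethylsilyl trifluoromethanesulfonate CC[Si](CC)(CC)OS(=O)(=O)C(F)(F)F; dimethyldioxirane CC1(C)OO1
Why: Rubottom oxidation: the enone can be enolised only at C8 (C10 is quaternary, the aldehyde has no α-hydrogen), the dioxirane should attack the enol ether anti to the C9 chain, and silyl migration gives the 8-silyloxy ketone with the C8 methyl cis to the C9 chain and the C10 methyl.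

Step 7
Reactants: 14 ring B enone aldehyde with C8 silyl ether; 15 3-methylbutan-2-one
Product: 18 cis-fused decalin 12-benzyloxy-1-hydroxy-3,7-dione 8-triethylsilyl ether (C1 epimers; target numbering), via ketone dianion 16 (not isolated), via aldolate 17 (not isolated)
Conditions: 15 (1.3 equiv), KH, THF, 25 °C; n-BuLi, TMEDA, 0 °C; then 14, −78 → 0 °C; aq NH4Cl
Reagents that add atoms: none
Why: Proposed new method: the α,α′-dianion of 15 reacts first at its more basic, less hindered CH2 terminus (C2) with the aldehyde carbon C1 of 14, and the tetrasubstituted enolate that remains (C4=C3–O−) then adds to C5 of the ring B enone in a 6-(enolendo)-exo-trig Michael closure. The closest known reactions are the aldol addition and alkylation of ketone α,α′-dianions at the less substituted carbon and the intramolecular Michael addition of ketone enolates to cyclohexenones; their union in one annulation of a 4-formylcyclohex-2-enone has not been shown. Ring A closes by axial attack of C4 on C5 from the face that carries the C10–C1 bond, so the new C5 stereocentre is fixed by C10 through the three-atom tether and H-5 ends syn to the C10 methyl (cis-decalin); C4 is not stereogenic and the C1 carbinol is removed in step 8. The step needs 1,2-addition to the aldehyde in preference to the enone and its ketone, which the far higher electrophilicity of the aldehyde at −78 °C should secure. It also needs the Michael closure to outrun retro-aldol cleavage and dehydration; 14 has no acidic hydrogen (C8 and C10 are quaternary) and the aldolate already carries the enolate on C4, so no further deprotonation at C2 is required.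

Step 8
Reactants: 18 cis-fused hydroxy diketone
Product: 20 cis-fused decalin 1-en-3-one 7-one (ring A enone; 12-OBn; 8-OSiEt3), via mesylate 19 (not isolated)
Conditions: MsCl, Et3N, CH2Cl2, 0 °C; then DBU, 25 °C
Reagents that add atoms: none
Why: Mesylation and E1cB elimination of the β-hydroxy ketone remove the C1 oxygen and give a ring A enone that has no enolisable hydrogen (C4 and C10 are quaternary).

Step 9
Reactants: 20 cis-fused enone ketone
Product: 22 C7 enol triflate (C6=C7) of 20, via potassium enolate 21 (not isolated)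
Conditions: KN(SiMe3)2, THF, −78 °C; PhNTf2, −78 → 0 °C
Reagents that add atoms: N-phenylbis(trifluoromethanesulfonimide) O=S(=O)(N(c1ccccc1)S(=O)(=O)C(F)(F)F)C(F)(F)F
Why: The C7 ketone can enolise only toward C6 (C8 is quaternary), so O-triflation should give a single enol triflate.

Step 10
Reactants: 22 enol triflate
Product: 23 cis-fused decalin 12-hydroxy-3-one 8-triethylsilyl ether (C1, C2, C6, C7 all CH2)
Conditions: H2 (1 atm), Pd/C, NaHCO3, EtOAc–EtOH, 25 °C
Reagents that add atoms: none
Why: One palladium-catalysed hydrogenation should hydrogenolyse the enol triflate C–O bond, saturate C6=C7 and the C1=C2 enone bond, and cleave the benzyl ether; no stereocentre is formed or touched.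

Step 11
Reactants: 23 hydroxy ketone
Product: 24 12-iodo-3-one 8-triethylsilyl ether
Conditions: I2, PPh3, imidazole, CH2Cl2, 0 °C
Reagents that add atoms: iodine II
Why: Appel iodination of the unhindered primary alcohol; the ketone and the tertiary silyl ether are inert.

Step 12
Reactants: 25 geranyl bromide; 26 1-(trimethylsilyl)propyne
Product: 28 (E)-trimethyl(6,10-dimethylundeca-5,9-dien-1-yn-1-yl)silane, via propargyl lithium 27 (not isolated)
Conditions: 26, n-BuLi, THF, −20 °C; then 25, −78 → 0 °C
Reagents that add atoms: none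
Why: SN2 alkylation of the lithiated silylpropyne at the primary allylic carbon keeps the (E)-alkene.

Step 13
Reactants: 28 silyl enyne
Product: 29 (E)-6,10-dimethylundeca-5,9-dien-1-yne
Conditions: K2CO3, MeOH, 25 °C
Reagents that add atoms: none
Why: Methanolysis of the alkynyl–silicon bond frees the terminal alkyne.

Step 14
Reactants: 29 terminal alkyne
Product: 31 (1E,5E)-1-iodo-2,6,10-trimethylundeca-1,5,9-triene, via alkenylalane 30 (not isolated)
Conditions: AlMe3, ZrCp2Cl2 (20 mol%), CH2Cl2, 0 → 25 °C; then I2, THF, −30 °C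
Reagents that add atoms: trimethylaluminium C[Al](C)C; iodine II
Why: Zirconium-catalysed carboalumination adds methyl and aluminium syn across the alkyne, and iodinolysis with retention gives the (E)-vinyl iodide that carries C13–C22.

Step 15
Reactants: 24 alkyl iodide; 31 vinyl iodide
Product: 33 cis-fused decalin 3-one 8-triethylsilyl ether with the complete C11–C22 side chain, via alkylzinc iodide 32 (not isolated)
Conditions: Zn dust, LiCl, THF, 40 °C; then 31, PdCl2(dppf) (5 mol%), 50 °C
Reagents that add atoms: none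
Why: Negishi sp3–sp2 coupling forms C12–C13 with retention of the alkene geometry; the alkylzinc tolerates the ketone and the silyl ether.

Step 16
Reactants: 33 ketone
Product: 34 (3S)-alcohol 8-triethylsilyl ether
Conditions: (R)-2-methyl-CBS-oxazaborolidine (1 equiv), catecholborane, toluene, −78 °C; aq NaOH
Reagents that add atoms: none
Why: Corey–Bakshi–Shibata reduction: the ketone lies between a small CH2 (C2) and a large quaternary carbon (C4), so reagent-controlled hydride delivery should give the (3S)-carbinol; catecholborane at −78 °C leaves the trisubstituted alkenes alone.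

Step 17
Reactants: 34 monosilyl ether
Product: 35 IN0670
Conditions: Bu4NF, THF, 40 °C
Reagents that add atoms: none
Why: Fluoride cleavage of the tertiary triethylsilyl ether frees the C8 alcohol.

**Compound list**
1 | 3-(benzyloxy)propanal | O=CCCOCc1ccccc1 | starting material
2 | 2-(triphenylphosphoranylidene)propanal | CC(C=O)=P(c1ccccc1)(c1ccccc1)c1ccccc1 | starting material
3 | (E)-5-(benzyloxy)-2-methylpent-2-enal | O=C/C(C)=C/CCOCc1ccccc1 | intermediate
4 | butan-2-one | CCC(C)=O | starting material
5 | N,N-dimethylformamide dimethyl acetal | COC(OC)N(C)C | starting material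
6 | (E)-1-(dimethylamino)pent-1-en-3-one | CCC(=O)/C=C/N(C)C | intermediate
7 | (2S,5S)-2,5-diphenylpyrrolidine | N1[C@H](c2ccccc2)CC[C@H]1c1ccccc1 | starting material
8 | (E)-1-[(2S,5S)-2,5-diphenylpyrrolidin-1-yl]pent-1-en-3-one | CCC(=O)/C=C/N1[C@H](c2ccccc2)CC[C@H]1c1ccccc1 | intermediate
9 | potassium (Z)-dienolate of 8 | [K+].C/C=C([O-])/C=C/N1[C@H](c2ccccc2)CC[C@H]1c1ccccc1 | intermediate
10 | (2S,5S)-1-[(1E,3Z)-3-(tert-butyldimethylsilyloxy)penta-1,3-dien-1-yl]-2,5-diphenylpyrrolidine | C/C=C(O[Si](C)(C)C(C)(C)C)/C=C/N1[C@H](c2ccccc2)CC[C@H]1c1ccccc1 | intermediate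
11 | Diels–Alder cycloadduct: 6-[2-(benzyloxy)ethyl]-4-(tert-butyldimethylsilyloxy)-2-[(2S,5S)-2,5-diphenylpyrrolidin-1-yl]-1,5-dimethylcyclohex-3-ene-1-carbaldehyde (C1 and C6 as in 12; C2 and C5 unassigned) | c1ccccc1COCC[C@@H]1[C@@](C(N2[C@H](c3ccccc3)CC[C@H]2c2ccccc2)C=C(O[Si](C)(C)C(C)(C)C)C1C)(C)C=O | intermediate
12 | (1S,6S)-6-[2-(benzyloxy)ethyl]-1,5-dimethyl-4-oxocyclohex-2-ene-1-carbaldehyde (C5 epimers) | c1ccccc1COCC[C@@H]1[C@@](C=CC(=O)C1C)(C)C=O | intermediate
13 | (1S,6S)-6-[2-(benzyloxy)ethyl]-1,5-dimethyl-4-(triethylsilyloxy)cyclohexa-2,4-diene-1-carbaldehyde | c1ccccc1COCC[C@@H]1[C@@](C=CC(O[Si](CC)(CC)CC)=C1C)(C)C=O | intermediate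
14 | (1S,5S,6R)-6-[2-(benzyloxy)ethyl]-1,5-dimethyl-4-oxo-5-(triethylsilyloxy)cyclohex-2-ene-1-carbaldehyde | c1ccccc1COCC[C@@H]1[C@@](C=CC(=O)[C@@]1(C)O[Si](CC)(CC)CC)(C)C=O | intermediate
15 | 3-methylbutan-2-one | CC(=O)C(C)C | starting material
16 | α,α′-dianion of 15 (potassium lithium salt) | [Li+].[K+].[CH2-]C([O-])=C(C)C | intermediate
17 | aldolate of 14 with 16 (C1 alkoxide; C3–C4 enolate) | [Li+].[K+].c1ccccc1COCC[C@@H]1[C@@](C=CC(=O)[C@@]1(C)O[Si](CC)(CC)CC)(C)C([O-])CC([O-])=C(C)C | intermediate
18 | cis-fused decalin: 12-benzyloxy-1-hydroxy-3,7-dioxo-8-triethylsilyloxy (target numbering; H-5 syn to C10 methyl; C1 epimers) | c1ccccc1COCC[C@@H]1[C@@]2(C)C(O)CC(=O)C(C)(C)[C@H]2CC(=O)[C@@]1(C)O[Si](CC)(CC)CC | intermediate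
19 | C1 mesylate of 18 | c1ccccc1COCC[C@@H]1[C@@]2(C)C(OS(C)(=O)=O)CC(=O)C(C)(C)[C@H]2CC(=O)[C@@]1(C)O[Si](CC)(CC)CC | intermediate
20 | cis-fused decalin: 1-en-3-one; 7-one; 12-benzyloxy; 8-triethylsilyloxy | c1ccccc1COCC[C@@H]1[C@@]2(C)C=CC(=O)C(C)(C)[C@H]2CC(=O)[C@@]1(C)O[Si](CC)(CC)CC | intermediate
21 | potassium C6=C7 enolate of 20 | c1ccccc1COCC[C@@H]1[C@@]2(C)C=CC(=O)C(C)(C)[C@H]2C=C([O-])[C@@]1(C)O[Si](CC)(CC)CC.[K+] | intermediate
22 | C7 enol triflate (C6=C7) of 20 | c1ccccc1COCC[C@@H]1[C@@]2(C)C=CC(=O)C(C)(C)[C@H]2C=C(OS(=O)(=O)C(F)(F)F)[C@@]1(C)O[Si](CC)(CC)CC | intermediate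
23 | cis-fused decalin: 12-hydroxy-3-one; 8-triethylsilyloxy | OCC[C@@H]1[C@@]2(C)CCC(=O)C(C)(C)[C@H]2CC[C@@]1(C)O[Si](CC)(CC)CC | intermediate
24 | cis-fused decalin: 12-iodo-3-one; 8-triethylsilyloxy | ICC[C@@H]1[C@@]2(C)CCC(=O)C(C)(C)[C@H]2CC[C@@]1(C)O[Si](CC)(CC)CC | intermediate
25 | geranyl bromide, (E)-1-bromo-3,7-dimethylocta-2,6-diene | CC(C)=CCC/C(C)=C/CBr | starting material
26 | 1-(trimethylsilyl)propyne | CC#C[Si](C)(C)C | starting material
27 | 3-lithio-1-(trimethylsilyl)propyne | [Li+].[CH2-]C#C[Si](C)(C)C | intermediate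
28 | (E)-trimethyl(6,10-dimethylundeca-5,9-dien-1-yn-1-yl)silane | CC(C)=CCC/C(C)=C/CCC#C[Si](C)(C)C | intermediate
29 | (E)-6,10-dimethylundeca-5,9-dien-1-yne | CC(C)=CCC/C(C)=C/CCC#C | intermediate
30 | dimethyl[(1E,5E)-2,6,10-trimethylundeca-1,5,9-trien-1-yl]alumane | CC(C)=CCC/C(C)=C/CC/C(C)=C/[Al](C)C | intermediate
31 | (1E,5E)-1-iodo-2,6,10-trimethylundeca-1,5,9-triene | CC(C)=CCC/C(C)=C/CC/C(C)=C/I | intermediate
32 | C12 alkylzinc iodide from 24 | I[Zn]CC[C@@H]1[C@@]2(C)CCC(=O)C(C)(C)[C@H]2CC[C@@]1(C)O[Si](CC)(CC)CC | intermediate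
33 | 3-oxo 8-triethylsilyl ether with full side chain | CC(C)=CCC/C(C)=C/CC/C(C)=C/CC[C@@H]1[C@@]2(C)CCC(=O)C(C)(C)[C@H]2CC[C@@]1(C)O[Si](CC)(CC)CC | intermediate
34 | (3S)-hydroxy 8-triethylsilyl ether | CC(C)=CCC/C(C)=C/CC/C(C)=C/CC[C@@H]1[C@@]2(C)CC[C@H](O)C(C)(C)[C@H]2CC[C@@]1(C)O[Si](CC)(CC)CC | intermediate
35 | IN0670 | CC(C)=CCC/C(C)=C/CC/C(C)=C/CC[C@@H]1[C@@]2(C)CC[C@H](O)C(C)(C)[C@H]2CC[C@@]1(C)O | target

**Step count**
Total: 17 steps. Longest linear sequence: 13 steps (2, 3, 4, 5, 6, 7, 8, 9, 10, 11, 15, 16, 17).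

**Steps most likely to fail**

Step 7 (Proposed new method). The aldolate may revert by retro-aldol cleavage, or the dianion may act as a base or add to the enone, before the Michael closure takes place. Fallback with known reactions, from 14 back to 20: Still–Gennari olefination of the aldehyde of 14 with bis(2,2,2-trifluoroethyl) (3-methyl-2-oxobutyl)phosphonate (KN(SiMe3)2, 18-crown-6, THF, −78 °C) should give the (Z)-enone F1. F1 has a single enolisable hydrogen (the isopropyl C4–H), and its cis double bond holds C4 over C5, so KOt-Bu in THF at −20 °C should close ring A by intramolecular Michael addition and give 20 directly, bypassing 18.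

Step 5. The β-substituted α-methyl enal may react slowly, and the auxiliary may discriminate the diene faces incompletely, which would erode the enantiomeric purity of everything downstream. Fallback from 6 and 3 back to 12: 6 is silylated (KN(SiMe3)2, TBSCl) to the achiral dimethylamino siloxy diene F2. Thermal cycloaddition with 3 gives the racemic cycloadduct F3, and HF work-up the racemic enone aldehyde F4. F4 is condensed with (1S,2S)-N,N′-dimethyl-1,2-diphenylethane-1,2-diamine; the aminal diastereomer F5 is separated by chromatography and hydrolysed on wet silica gel to enantiopure 12.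

Step 6. Silyl transfer to or oxidation of the free aldehyde may compete, and facial selectivity at C8 may be poor. Fallback from 12 back to 14: the aldehyde is protected as the dimethyl acetal F6 (HC(OMe)3, pyridinium tosylate, MeOH). LiN(i-Pr)2 and then 2-(phenylsulfonyl)-3-phenyloxaziridine hydroxylate the C8 enolate anti to the C9 chain to give the hydroxy ketone F7. Et3SiOTf with 2,6-lutidine gives the silyl ether F8, and oxalic acid on wet silica gel releases the aldehyde to give 14.

**Further compounds**
F1 | step 7 | (Z)-enone: 14 with CHO replaced by (Z)-CH=CH–C(=O)–CH(CH3)2 | c1ccccc1COCC[C@@H]1[C@@](C=CC(=O)[C@@]1(C)O[Si](CC)(CC)CC)(C)/C=C\C(=O)C(C)C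
F2 | step 5 | (1E,3Z)-3-(tert-butyldimethylsilyloxy)-N,N-dimethylpenta-1,3-dien-1-amine | C/C=C(O[Si](C)(C)C(C)(C)C)/C=C/N(C)C
F3 | step 5 | racemic dimethylamino cycloadduct (one enantiomer drawn) | c1ccccc1COCC[C@@H]1[C@@](C(N(C)C)C=C(O[Si](C)(C)C(C)(C)C)C1C)(C)C=O
F4 | step 5 | racemic form of 12 (one enantiomer drawn) | c1ccccc1COCC[C@@H]1[C@@](C=CC(=O)C1C)(C)C=O
F5 | step 5 | aminal of 12 with the (1S,2S)-diamine: (4S,5S)-1,3-dimethyl-4,5-diphenylimidazolidin-2-yl in place of CHO | c1ccccc1COCC[C@@H]1[C@@](C=CC(=O)C1C)(C)C1N(C)[C@@H](c2ccccc2)[C@H](c2ccccc2)N1C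
F6 | step 6 | dimethyl acetal of 12 | c1ccccc1COCC[C@@H]1[C@@](C=CC(=O)C1C)(C)C(OC)OC
F7 | step 6 | C8 hydroxy ketone dimethyl acetal | c1ccccc1COCC[C@@H]1[C@@](C=CC(=O)[C@@]1(C)O)(C)C(OC)OC
F8 | step 6 | dimethyl acetal of 14 | c1ccccc1COCC[C@@H]1[C@@](C=CC(=O)[C@@]1(C)O[Si](CC)(CC)CC)(C)C(OC)OC
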